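**Remark on the structure.** The SMILES is taken as definitive. The locant string of the name uses position 3 twice and is read as 3-hydroxy-5,3′-dimethoxy: ring A has OH at C3 and OMe at C5, ring B has OMe at C3′. The target has no stereocentre.

## Structural features

The target is an achiral array of four benzene rings. A pentasubstituted central ring (ring A) is joined at C1 through a CH2–CH2 bridge to a 3-methoxyphenyl ring (ring B), and at C2 and C6 through single CH2 groups to two 4-hydroxyphenyl rings (rings C and D). Ring A also carries OH at C3 and OMe at C5, and its only hydrogen is at C4. Its carbon substituents are therefore symmetric about the C1–C4 axis, and only the two oxygens differ. Nothing configurational has to be set or kept. The fragile groups are the three free phenols, above all the electron-rich resorcinol-type ring A with its open C4 position, and the two diarylmethane CH2 groups, which are open to oxidation and to deprotonation by strong bases. The real difficulty is the contiguous C6–C1–C2 array: the bond from C1 to the bridge is flanked by two benzyl groups, which penalises any intermolecular bond formation at C1. The key step exploits the C1(ring A)–CH2–CH2–C1′(ring B) bridge, which is the two carbons of a vinyl group with one aryl added to each. With boron on the carbon next to ring A, the crowded C1–C bond can be made by a 1,2-shift inside a boron ate complex, and the boron is later replaced by hydrogen.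

## Logic of the disconnections

**14 ⇒ 13.** The three phenolic O–H bonds are traced back to O–CH2Ph bonds. Every earlier stage uses an aryllithium, a boronate or a benzylic cation, none of which tolerates a free phenol, and one kind of ether on all three oxygens can be removed in a single operation. The skeleton is unchanged, but 13 has no acidic hydrogen and no oxidation-prone phenol. The forward step must cleave three aryl benzyl ethers without touching the methyl ethers or the diarylmethane and bibenzyl C–C bonds.

**13 ⇒ 12.** The C–H bond at the bridge carbon next to ring A is replaced by a C–B bond. Boron stands there only because it is the residue of the coupling that builds the bridge. The cost is one meaningless stereocentre in 12 and one extra step. The forward step is a protodeboronation of a crowded secondary benzylic boronic ester, which must run without acid so that the benzyl ethers survive.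

**12 ⇒ 6 + 9 + 8, through 10 and 11.** Two bonds are cut: C1 of ring A to the boron-bearing carbon, and the bridge CH2 to ring B. Cutting here turns the most hindered bond of the molecule into an intramolecular migration from boron, and reduces 12 to an aryl bromide holding all of ring A, a two-carbon unit and a simple triflate. The demands are as follows.
- The metallate shift must outrun direct transfer of a group from boron to palladium, which requires a cationic palladium centre.
- The exchange that converts 6 into 10 releases bromide, which would occupy the site needed for alkene binding. The precursor skeleton is kept, and the shortfall is met by a potassium triflate additive that precipitates the bromide.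
- 10 must be trapped by 9 at low temperature, before it can take a proton from a benzylic CH2 group.

**8 ⇒ 7.** The O–S bond of the sulfonate is cut. A triflate is chosen over a halide as the electrophile because it brings no coordinating anion to palladium. The forward step is a routine O-sulfonylation.

**6 ⇒ 2 + two molecules of 3, through 4 and 5.** The two aryl–CH2 bonds flanking the bromine are cut. Each of these positions is para to one ether oxygen and ortho to the other, so they are the natural sites of electrophilic substitution. This removes both side rings in one operation and leaves a trisubstituted benzene. The forward step must alkylate twice and only twice, avoid the position between the two oxygens, and leave the benzyl ethers intact under acid catalysis.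

**2 ⇒ 1.** The O–CH2Ph bond on ring A is cut. Compound 1 already has bromine meta to both oxygens, a position that electrophilic halogenation could not reach, and already has the two oxygens differentiated. The forward step is a simple etherification.

## Other disconnections considered

**Alternative 1:** The cut goes through ring A itself, at C6–C1 and C4–C5, so that the arene is traced back to a cyclohexane-1,3-dione.
- Forward key step: NaOMe would add dimethyl 2-[4-(benzyloxy)benzyl]malonate A2 to the β-carbon of (E)-3-[4-(benzyloxy)benzyl]-6-(3-methoxyphenyl)hex-3-en-2-one A1. The methyl ketone enolate of the adduct would then close onto one ester to give the dioxo ester A3. Ester removal, dehydrogenative aromatisation with mono-O-methylation, and debenzylation would follow.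
- In its favour: every substituent of ring A is placed by the connectivity of two acyclic pieces, so no arene substitution regiochemistry arises. The key step needs no organolithium and no palladium. After decarboxylation the dione is constitutionally symmetric, so methylation of either oxygen leads to the same arene. On the O3/O5 differentiation it is therefore the equal of the chosen plan, which obtains that differentiation from starting material 1.
- Against it: the Michael step must join a fully substituted malonate carbon to the β-carbon of an α,β-disubstituted enone. That addition is crowded and reversible, and deconjugation of A1 toward its benzylic positions competes. A1 itself needs a regiocontrolled condensation. The late aromatisation must oxidise a ring bearing three benzylic side chains and 4-alkoxybenzyl units, which quinone oxidants attack, while hot palladium on carbon would strip the benzyl ethers.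
- Comparison: about nine or ten operations against six, so it is weaker in step economy. Its risk is spread over three steps (Michael addition, aromatisation, mono-methylation) and not concentrated in one.

**Alternative 2:** Three bonds to ring A are cut at once: C2–CH2, C6–CH2 and C1–C(bridge). This leaves 1-(benzyloxy)-3-iodo-5-methoxybenzene A4, two equivalents of 4-(benzyloxy)benzyl chloride A5, and 3-methoxystyrene A6.
- Forward key step: a Catellani reaction under Pd(OAc)2, tri(2-furyl)phosphine, norbornene and Cs2CO3. The arylpalladium from A4 would be relayed by norbornene to both ortho positions, each being benzylated by A5 through a palladacycle that passes through tetravalent palladium. After norbornene extrusion, the di-ortho-substituted arylpalladium would be terminated by a Heck reaction with A6 to give the stilbene A7. One hydrogenation would then saturate the alkene and remove the three benzyl groups.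
- In its favour: it is the shortest route, three steps from the phenol precursor of A4 against six. The benzyl positions are dictated by the iodide and not by electrophilic substitution preferences. No cryogenic organolithium is used and no boron has to be removed. On step economy and on regiochemical certainty of the benzyl positions it is better than the chosen plan.
- Against it: both ortho C–H bonds of A4 are flanked by an alkoxy group, the pattern for which ortho palladation in the norbornene relay is most sluggish, and two such events are needed. The electron-rich benzylic chloride A5 can add directly to zerovalent palladium and couple with A6, or be consumed by the carbonate base. Four components must also react in a fixed order.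
- Comparison: the chosen plan separates the introduction of the benzyl groups from the construction of the bridge and asks only one chemoselectivity of its key step. The alternative puts three selectivity demands into one flask. If the double ortho-benzylation next to the alkoxy groups proved workable, it would be the superior route.

**Alternative 3:** Ring A is cut at C1–C6 and C2–C3 into two pieces. The diene 5-[4-(benzyloxy)phenyl]-1,3-dimethoxy-1-(trimethylsilyloxy)penta-1,3-diene A8 supplies C3 to C6 with both oxygens. The ynone 1-[4-(benzyloxy)phenyl]-5-(3-methoxyphenyl)pent-2-yn-1-one A9 supplies C1 and C2 with the bridge and one benzylic carbon at the ketone level.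
- Forward key step: on heating, the substituted terminus of the diene would bond to the β-carbon of the ynone and the ketene acetal carbon to the α-carbon. Loss of methanol and of the silyl group would aromatise the adduct to the chelated hydroxy benzophenone A10. Reduction of the diaryl ketone to CH2 and debenzylation would finish the synthesis.
- In its favour: the polarity of both partners fixes the orientation, so all six positions of ring A are set in one step. The free hydroxyl arises next to the carbonyl, so O3 and O5 are distinguished without selective protection. On regiochemical control of the ring A pattern it is the equal of, or better than, the Friedel–Crafts step of the chosen plan.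
- Against it: the diene is substituted at its reacting terminus and the ynone carries an alkyl group at its β-carbon. Both slow the cycloaddition and favour silyl transfer or simple conjugate addition at the temperatures needed. A8 is hydrolytically labile and must be made from a γ-substituted β-methoxy enoate. A further reduction next to a free phenol is added.
- Comparison: about eight or nine steps against six. The key step is mechanistically well matched, but it asks more of its substrates, and more functional-group adjustment follows it than follows the conjunctive coupling.

Key step: step 4

## Route

Step 1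
Reactants: 1 3-bromo-5-methoxyphenol
Product: 2 1-(benzyloxy)-3-bromo-5-methoxybenzene
Conditions: BnBr (1.1 equiv), K2CO3, DMF, rt
Reagents that add atoms: benzyl bromide, BrCc1ccccc1
Why: Williamson ether synthesis; the phenoxide formed with K2CO3 displaces bromide from benzyl bromide, and the aryl bromide and methyl ether are inert.

Step 2
Reactants: 2 1-(benzyloxy)-3-bromo-5-methoxybenzene; 3 4-(benzyloxy)benzyl alcohol (2.2 equiv)
Product: 6 1-(benzyloxy)-2,4-bis[4-(benzyloxy)benzyl]-3-bromo-5-methoxybenzene, via mono-benzylated arene 4 (not isolated), via isomeric mono-benzylated arene 5 (not isolated)
Conditions: TsOH·H2O (5 mol%), HFIP–CH2Cl2, 0 °C to rt, slow addition of 3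
Reagents that add atoms: none
Why: Twofold Friedel–Crafts benzylation; the acid in the ionising solvent turns 3 into a 4-alkoxybenzyl cation, which attacks 2 at the two positions that are para to one ether oxygen, ortho to the other and ortho to bromine (the usual sites of substitution in 5-substituted resorcinol diethers), giving 4 and 5 and then 6. Once a benzyl group is in place the neighbouring alkoxy group must turn its alkyl group toward the position between the two oxygens, which should shield that site from the second and from a third alkylation. Ring A of 2 is far more nucleophilic than the mono-alkoxy ring of 3, slow addition keeps self-condensation of 3 low, and aryl benzyl ethers tolerate catalytic sulfonic acid at room temperature.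

Step 3
Reactants: 7 3-methoxyphenol
Product: 8 3-methoxyphenyl trifluoromethanesulfonate
Conditions: Tf2O (1.1 equiv), pyridine, CH2Cl2, 0 °C
Reagents that add atoms: trifluoromethanesulfonic anhydride, O=S(=O)(OS(=O)(=O)C(F)(F)F)C(F)(F)F
Why: O-sulfonylation of a phenol with triflic anhydride, with pyridine as base; no other reactive group is present.

Step 4
Reactants: 6 1-(benzyloxy)-2,4-bis[4-(benzyloxy)benzyl]-3-bromo-5-methoxybenzene; 9 vinylboronic acid pinacol ester; 8 3-methoxyphenyl trifluoromethanesulfonate
Product: 12 2-{1-[3-(benzyloxy)-2,6-bis[4-(benzyloxy)benzyl]-5-methoxyphenyl]-2-(3-methoxyphenyl)ethyl}-4,4,5,5-tetramethyl-1,3,2-dioxaborolane (mixture of enantiomers), via aryllithium 10 (not isolated), via lithium aryl(vinyl)boronate complex 11 (not isolated)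
Conditions: t-BuLi (2.0 equiv), THF, −78 °C; 9, −78 °C to rt; then KOTf (2 equiv), 8 (1.1 equiv), Pd(OAc)2 (5 mol%), 1,1′-bis[bis(4-methoxy-3,5-dimethylphenyl)phosphino]-2,2′-bis[(dimethylamino)(phenyl)methyl]ferrocene (6 mol%, either enantiomer), THF, 60 °C
Reagents that add atoms: none
Why: Bromine–lithium exchange with two equivalents of t-BuLi (the second destroys the tert-butyl bromide formed) should give 10 much faster than any benzylic deprotonation at −78 °C, and 10 adds to the empty orbital on boron of 9 to give the four-coordinate boronate 11. Zerovalent palladium, formed in the flask from Pd(OAc)2 and the bisphosphine, inserts into the C–O bond of 8; because triflate does not bind and KOTf removes bromide as KBr, the divalent arylpalladium is cationic and can coordinate the vinyl group of 11. This π-activation triggers a 1,2-metallate shift in which ring A moves from boron to the adjacent carbon anti to palladium while palladium bonds to the terminal CH2, and reductive elimination from the β-boryl alkylpalladium then forms the CH2–ring B bond. The closest known reaction type is the palladium-catalysed conjunctive cross-coupling of vinylboron ate complexes with aryl triflates, applied here to a di-ortho-substituted migrating aryl. No ring is closed. One stereocentre, the boron-bearing carbon, is created; its configuration is decided by the face of the vinyl group that the ligand-bound palladium selects, and it is of no consequence because step 5 turns this carbon into CH2. The step needs chemoselectivity for the metallate shift over direct boron-to-palladium transfer of the vinyl or aryl group and over β-hydride elimination: the two ortho benzyl groups make ring A a poor transmetallating group but do not block its intramolecular shift, the boron is already four-coordinate, and the chelating bisphosphine leaves no vacant site for β-hydride elimination.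

Step 5
Reactants: 12 2-{1-[3-(benzyloxy)-2,6-bis[4-(benzyloxy)benzyl]-5-methoxyphenyl]-2-(3-methoxyphenyl)ethyl}-4,4,5,5-tetramethyl-1,3,2-dioxaborolane
Product: 13 1-(benzyloxy)-2,4-bis[4-(benzyloxy)benzyl]-5-methoxy-3-[2-(3-methoxyphenyl)ethyl]benzene
Conditions: CsF (2 equiv), H2O (3 equiv), 1,4-dioxane, 60–80 °C
Reagents that add atoms: none
Why: Base-promoted protodeboronation of a secondary benzylic boronic ester; fluoride or hydroxide adds to boron, and the benzylic C–B bond of the resulting boronate, weakened by ring A and by the strain between the boryl group and the two ortho benzyl groups, is cleaved by protonation from water. Benzyl ethers, methyl ethers and the diarylmethane positions are inert to these non-acidic, non-oxidising conditions, and the stereocentre disappears as the carbon becomes CH2.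

Step 6
Reactants: 13 1-(benzyloxy)-2,4-bis[4-(benzyloxy)benzyl]-5-methoxy-3-[2-(3-methoxyphenyl)ethyl]benzene
Product: 14 2,4-bis(4-hydroxybenzyl)-5-methoxy-3-[2-(3-methoxyphenyl)ethyl]phenol (the target, 3-hydroxy-2,6-bis(4-hydroxybenzyl)-5,3′-dimethoxybibenzyl)
Conditions: H2 (1 atm), palladium on carbon (10 wt% Pd), EtOAc–MeOH, rt
Reagents that add atoms: none
Why: Catalytic hydrogenolysis of three aryl benzyl ethers; the O–CH2Ph bonds are cleaved while aryl methyl ethers and the diarylmethane and bibenzyl C–C bonds are not reduced under these conditions, and no alkene, halogen or boron remains to interfere.

## Compound list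

1 | 3-bromo-5-methoxyphenol | COc1cc(O)cc(Br)c1 | starting material
2 | 1-(benzyloxy)-3-bromo-5-methoxybenzene | COc1cc(Br)cc(OCc2ccccc2)c1 | intermediate
3 | 4-(benzyloxy)benzyl alcohol | OCc1ccc(OCc2ccccc2)cc1 | starting material
4 | 1-(benzyloxy)-2-[4-(benzyloxy)benzyl]-3-bromo-5-methoxybenzene (benzyl group para to OMe) | COc1cc(OCc2ccccc2)c(Cc2ccc(OCc3ccccc3)cc2)c(Br)c1 | intermediate (not isolated)
5 | 5-(benzyloxy)-2-[4-(benzyloxy)benzyl]-1-bromo-3-methoxybenzene (benzyl group para to OBn) | COc1cc(OCc2ccccc2)cc(Br)c1Cc1ccc(OCc2ccccc2)cc1 | intermediate (not isolated)
6 | 1-(benzyloxy)-2,4-bis[4-(benzyloxy)benzyl]-3-bromo-5-methoxybenzene | COc1cc(OCc2ccccc2)c(Cc2ccc(OCc3ccccc3)cc2)c(Br)c1Cc1ccc(OCc2ccccc2)cc1 | intermediate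
7 | 3-methoxyphenol | COc1cccc(O)c1 | starting material
8 | 3-methoxyphenyl trifluoromethanesulfonate | COc1cccc(OS(=O)(=O)C(F)(F)F)c1 | intermediate
9 | vinylboronic acid pinacol ester (4,4,5,5-tetramethyl-2-vinyl-1,3,2-dioxaborolane) | C=CB1OC(C)(C)C(C)(C)O1 | starting material
10 | [3-(benzyloxy)-2,6-bis[4-(benzyloxy)benzyl]-5-methoxyphenyl]lithium | [Li]c1c(Cc2ccc(OCc3ccccc3)cc2)c(OCc2ccccc2)cc(OC)c1Cc1ccc(OCc2ccccc2)cc1 | intermediate (not isolated)
11 | lithium [3-(benzyloxy)-2,6-bis[4-(benzyloxy)benzyl]-5-methoxyphenyl](vinyl)(pinacolato)borate | [Li+].C=C[B-]1(OC(C)(C)C(C)(C)O1)c1c(Cc2ccc(OCc3ccccc3)cc2)c(OCc2ccccc2)cc(OC)c1Cc1ccc(OCc2ccccc2)cc1 | intermediate (not isolated)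
12 | 2-{1-[3-(benzyloxy)-2,6-bis[4-(benzyloxy)benzyl]-5-methoxyphenyl]-2-(3-methoxyphenyl)ethyl}-4,4,5,5-tetramethyl-1,3,2-dioxaborolane (one stereocentre, configuration not defined and not needed) | COc1cccc(CC(B2OC(C)(C)C(C)(C)O2)c2c(Cc3ccc(OCc4ccccc4)cc3)c(OCc3ccccc3)cc(OC)c2Cc2ccc(OCc3ccccc3)cc2)c1 | intermediate
13 | 1-(benzyloxy)-2,4-bis[4-(benzyloxy)benzyl]-5-methoxy-3-[2-(3-methoxyphenyl)ethyl]benzene | COc1cccc(CCc2c(Cc3ccc(OCc4ccccc4)cc3)c(OCc3ccccc3)cc(OC)c2Cc2ccc(OCc3ccccc3)cc2)c1 | intermediate
14 | 2,4-bis(4-hydroxybenzyl)-5-methoxy-3-[2-(3-methoxyphenyl)ethyl]phenol (achiral) | COc1cccc(CCc2c(Cc3ccc(O)cc3)c(O)cc(OC)c2Cc2ccc(O)cc2)c1 | target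

## Step count and least certain steps

Total: 6 steps. Longest linear sequence: 5 steps (steps 1, 2, 4, 5, 6); step 3 is a one-step branch.

**Step 4 (key step).** Three things are most likely to go wrong.
- The metallate shift of the di-ortho-substituted aryl may be slow, so that direct transfer of the vinyl group from boron to palladium takes over.
- The aryllithium may be quenched by proton transfer from a doubly benzylic CH2 group before it is borylated.
- Bromide left in solution may block alkene binding if its precipitation as KBr is incomplete.

The fallback avoids both the aryllithium and the migration and sets out from 6. Hydroboration of 3-methoxystyrene A6 with 9-borabicyclo[3.3.1]nonane in THF would give 9-[2-(3-methoxyphenyl)ethyl]-9-borabicyclo[3.3.1]nonane F1. A B-alkyl Suzuki–Miyaura coupling of F1 with 6 (Pd(OAc)2, 2-dicyclohexylphosphino-2′,6′-dimethoxybiphenyl, K3PO4, THF–H2O, 65–80 °C) should then form the C1–CH2 bond directly. This ligand class is known to couple 2,6-disubstituted aryl halides with primary alkylboranes. The fallback comes back to the route at 13, so step 5 is no longer needed.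

**Step 2.** The likely failures are alkylation at the position between the two ether oxygens, a third alkylation, self-condensation of the benzylic alcohol, and acid-induced loss or migration of a benzyl ether. The fallback sets out from 2 and replaces cation chemistry by cross-coupling. Twofold iodination (N-iodosuccinimide, catalytic CF3CO2H, MeCN) at the same two positions would give 1-(benzyloxy)-3-bromo-2,4-diiodo-5-methoxybenzene F2. Zinc insertion into 4-(benzyloxy)benzyl chloride A5 (Zn dust, LiCl, THF) would give 4-(benzyloxy)benzylzinc chloride F3. A Negishi coupling of F2 with two equivalents of F3 (Pd(PPh3)4, THF, rt to 50 °C) should react at the two C–I bonds and leave the more hindered and less reactive C–Br bond. The fallback comes back to the route at 6.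

**Step 5.** The boron sits between two ortho benzyl groups, so boronate formation, and with it C–B cleavage, may be slow or incomplete. The fallback sets out from 12 and removes boron by oxidation and reduction. Oxidation (H2O2, NaOH, THF, 0 °C) would give 1-[3-(benzyloxy)-2,6-bis[4-(benzyloxy)benzyl]-5-methoxyphenyl]-2-(3-methoxyphenyl)ethanol F4. Hydrogenation of F4 (H2, palladium on carbon, EtOAc–AcOH, trace HCl) should remove the benzylic hydroxyl, either by direct C–O hydrogenolysis or by dehydration to the stilbene and hydrogenation, together with the three benzyl groups. The fallback comes back to the route at 14 in the same number of steps.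

## Further compounds

F1 | step 4 | 9-[2-(3-methoxyphenyl)ethyl]-9-borabicyclo[3.3.1]nonane | COc1cccc(CCB2C3CCCC2CCC3)c1
F2 | step 2 | 1-(benzyloxy)-3-bromo-2,4-diiodo-5-methoxybenzene | COc1cc(OCc2ccccc2)c(I)c(Br)c1I
F3 | step 2 | 4-(benzyloxy)benzylzinc chloride | Cl[Zn]Cc1ccc(OCc2ccccc2)cc1
F4 | step 5 | 1-[3-(benzyloxy)-2,6-bis[4-(benzyloxy)benzyl]-5-methoxyphenyl]-2-(3-methoxyphenyl)ethanol (mixture of enantiomers) | COc1cccc(CC(O)c2c(Cc3ccc(OCc4ccccc4)cc3)c(OCc3ccccc3)cc(OC)c2Cc2ccc(OCc3ccccc3)cc2)c1
A1 | alternative 1 | (E)-3-[4-(benzyloxy)benzyl]-6-(3-methoxyphenyl)hex-3-en-2-one | CC(=O)/C(Cc1ccc(OCc2ccccc2)cc1)=C/CCc1cccc(OC)c1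
A2 | alternative 1 | dimethyl 2-[4-(benzyloxy)benzyl]malonate | COC(=O)C(Cc1ccc(OCc2ccccc2)cc1)C(=O)OC
A3 | alternative 1 | methyl 1,3-bis[4-(benzyloxy)benzyl]-2-[2-(3-methoxyphenyl)ethyl]-4,6-dioxocyclohexane-1-carboxylate (mixture of diastereomers) | COC(=O)C1(Cc2ccc(OCc3ccccc3)cc2)C(CCc2cccc(OC)c2)C(Cc2ccc(OCc3ccccc3)cc2)C(=O)CC1=O
A4 | alternative 2 | 1-(benzyloxy)-3-iodo-5-methoxybenzene | COc1cc(I)cc(OCc2ccccc2)c1
A5 | alternative 2 | 4-(benzyloxy)benzyl chloride | ClCc1ccc(OCc2ccccc2)cc1
A6 | alternative 2 | 3-methoxystyrene | C=Cc1cccc(OC)c1
A7 | alternative 2 | (E)-3-(benzyloxy)-2,6-bis[4-(benzyloxy)benzyl]-5,3′-dimethoxystilbene | COc1cccc(/C=C/c2c(Cc3ccc(OCc4ccccc4)cc3)c(OCc3ccccc3)cc(OC)c2Cc2ccc(OCc3ccccc3)cc2)c1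
A8 | alternative 3 | 5-[4-(benzyloxy)phenyl]-1,3-dimethoxy-1-(trimethylsilyloxy)penta-1,3-diene (double-bond geometry not defined) | COC(O[Si](C)(C)C)=CC(OC)=CCc1ccc(OCc2ccccc2)cc1
A9 | alternative 3 | 1-[4-(benzyloxy)phenyl]-5-(3-methoxyphenyl)pent-2-yn-1-one | O=C(C#CCCc1cccc(OC)c1)c1ccc(OCc2ccccc2)cc1
A10 | alternative 3 | [4-(benzyloxy)phenyl]{3-[4-(benzyloxy)benzyl]-6-hydroxy-4-methoxy-2-[2-(3-methoxyphenyl)ethyl]phenyl}methanone | COc1cccc(CCc2c(C(=O)c3ccc(OCc4ccccc4)cc3)c(O)cc(OC)c2Cc2ccc(OCc3ccccc3)cc2)c1
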